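The route rests on cutting the C10–C11 bond beside the trans-oxirane (ring O–C9–C10), which is read as the closed form of an anti C9-chloro/C10-hydroxy pair. The key step adds n-heptylmagnesium bromide to the aldehyde carbon (future C10) of (S)-2-chloro-7-(trimethylsilyl)hepta-4,6-diynal: one operation attaches the C11–C17 chain and sets C10 under control of the C9 chloride, without closing a ring. The precursor is a linear aldehyde carrying the silyl-capped C4–C7 diyne, the C8 methylene and the catalyst-installed C9 chloride. Base then closes the oxirane with inversion at C9 and frees the diyne for enantioselective addition to acrolein (C1–C3) and esterification with linoleic acid.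

Key step: step 4

Numbering used: C1–C2 vinyl, C3 ester carbinol, C4–C7 diyne, C8 methylene, C9–C10 oxirane, C11–C17 heptyl; the target is (3S,9R,10R) with a (9Z,12Z)-octadecadienoyl ester.

Assumption: the facial sense of the two catalyst-controlled steps is taken from the usual models ((2R,5R)-2,5-diphenylpyrrolidine gives the 2S chloride; the (R,R) ligand sends the alkynylzinc to the Re face of acrolein, giving 3S). Each is to be confirmed by Mosher ester analysis on first use, and the antipodal catalyst is used if the sense proves opposite.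

Step 1
Reactants: 1 1,4-bis(trimethylsilyl)buta-1,3-diyne; 2 oxetane
Product: 4 7-(trimethylsilyl)hepta-4,6-diyn-1-ol, via lithium (trimethylsilyl)butadiynide 3 (not isolated)
Conditions: MeLi·LiBr, Et2O, 0 °C → rt; then THF, BF3·OEt2, −78 °C; H2O work-up
Reagents that add atoms: none
Why: Removal of one silyl group by MeLi·LiBr gives the lithium diynide, which opens BF3-activated oxetane by SN2 attack (Lewis-acid-promoted alkynylation of a cyclic ether), forming the C7–C8 bond and delivering C8–C10 as a primary alcohol without any stereocentre.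

Step 2
Reactants: 4 7-(trimethylsilyl)hepta-4,6-diyn-1-ol
Product: 5 7-(trimethylsilyl)hepta-4,6-diynal
Conditions: Dess–Martin periodinane, CH2Cl2, 0 °C → rt
Reagents that add atoms: none
Why: Dess–Martin oxidation should stop cleanly at the aldehyde under neutral, anhydrous conditions that leave the silyl diyne untouched.

Step 3
Reactants: 5 7-(trimethylsilyl)hepta-4,6-diynal
Product: 6 (S)-2-chloro-7-(trimethylsilyl)hepta-4,6-diynal
Conditions: (2R,5R)-2,5-diphenylpyrrolidine (10 mol %), N-chlorosuccinimide, CH2Cl2, 0 °C → rt; pentane, filter, concentrate cold, use at once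
Reagents that add atoms: N-chlorosuccinimide, O=C1CCC(=O)N1Cl
Why: In this organocatalytic α-chlorination by enamine catalysis, the enamine of the C2-symmetric amine is chlorinated on the face left open by the flanking phenyl group, which sets the 2S centre (future C9) under catalyst control.

Step 4
Reactants: 6 (S)-2-chloro-7-(trimethylsilyl)hepta-4,6-diynal; 7 n-heptylmagnesium bromide
Product: 8 (6S,7R)-6-chloro-1-(trimethylsilyl)tetradeca-1,3-diyn-7-ol
Conditions: C7H15MgBr (Et2O solution), THF, −78 °C; pH 7 buffer quench at −78 °C
Reagents that add atoms: none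
Why: The Grignard reagent adds 1,2 to the aldehyde carbon, forming the C10–C11 bond and a magnesium alkoxide that is protonated on quench; the closest known reaction type is the anti-selective addition of organolithium and Grignard reagents to enantioenriched α-chloroaldehydes. No ring is closed in this step. The new C10 carbinol centre (7R in 8) is controlled by the existing C9 chloride: in the Cornforth (polar Felkin–Anh) transition state the C–Cl and C=O dipoles are opposed and the heptyl group approaches past the small hydrogen, which should give the 1,2-anti chlorohydrin. The step needs diastereofacial selectivity at the carbonyl and chemoselectivity for addition over α-deprotonation or loss of HCl. The strongly dipolar, unbranched α-chloro aldehyde secures the first, and low temperature, a primary Grignard reagent of modest basicity, freshly made chloroaldehyde and a cold quench secure the second. The silyl-capped diyne carries no acidic C–H and should be inert to the reagent.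

Step 5
Reactants: 8 (6S,7R)-6-chloro-1-(trimethylsilyl)tetradeca-1,3-diyn-7-ol
Product: 10 (2R,3R)-2-heptyl-3-(penta-2,4-diyn-1-yl)oxirane, via (6S,7R)-6-chlorotetradeca-1,3-diyn-7-ol 9 (not isolated)
Conditions: K2CO3, MeOH, 0 °C → rt
Reagents that add atoms: none
Why: Methanolysis of the alkynyl–silicon bond frees the diyne terminus, and the C10 alkoxide then displaces the C9 chloride from the rear in a 3-exo-tet Williamson closure, so inversion at C9 turns the anti chlorohydrin into the trans (9R,10R) oxirane while C10 is untouched.

Step 6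
Reactants: 10 (2R,3R)-2-heptyl-3-(penta-2,4-diyn-1-yl)oxirane; 11 acrolein
Product: 13 (3S)-8-[(2R,3R)-3-heptyloxiran-2-yl]oct-1-ene-4,6-diyn-3-ol, via methylzinc diynide 12 (not isolated)
Conditions: Me2Zn, 2,6-bis{[(2R)-2-(hydroxydiphenylmethyl)pyrrolidin-1-yl]methyl}-4-methylphenol ((R,R)-ProPhenol, 20 mol %), Ph3P=O (40 mol %), toluene, 0 → 4 °C; then acrolein, 4 °C; aqueous work-up
Reagents that add atoms: none
Why: In this catalytic asymmetric alkynylation of an aldehyde, a reaction type established for terminal 1,3-diynes and enals, the zinc diynide formed with Me2Zn is delivered inside the dinuclear zinc–ligand pocket to the Re face of acrolein, forming the C3–C4 bond and setting 3S under catalyst control, with no influence expected from the remote oxirane centres.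

Step 7
Reactants: 13 (3S)-8-[(2R,3R)-3-heptyloxiran-2-yl]oct-1-ene-4,6-diyn-3-ol; 14 linoleic acid
Product: 15 (3S)-8-[(2R,3R)-3-heptyloxiran-2-yl]oct-1-ene-4,6-diyn-3-yl (9Z,12Z)-octadeca-9,12-dienoate
Conditions: N,N'-dicyclohexylcarbodiimide (DCC), 4-(dimethylamino)pyridine (DMAP, cat.), CH2Cl2, 0 °C → rt, argon, dark
Reagents that add atoms: none
Why: In the Steglich esterification the carbodiimide-activated acid is passed by DMAP to the alcohol oxygen, so the C3–O bond is never broken and 3S is retained, while the neutral conditions should spare the oxirane, the diyne and the skipped Z,Z-diene.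

Compound list
1 | 1,4-bis(trimethylsilyl)buta-1,3-diyne | C[Si](C)(C)C#CC#C[Si](C)(C)C | starting material
2 | oxetane | C1COC1 | starting material
3 | lithium (trimethylsilyl)butadiynide | [Li]C#CC#C[Si](C)(C)C | intermediate
4 | 7-(trimethylsilyl)hepta-4,6-diyn-1-ol | C[Si](C)(C)C#CC#CCCCO | intermediate
5 | 7-(trimethylsilyl)hepta-4,6-diynal | C[Si](C)(C)C#CC#CCCC=O | intermediate
6 | (S)-2-chloro-7-(trimethylsilyl)hepta-4,6-diynal | C[Si](C)(C)C#CC#CC[C@H](Cl)C=O | intermediate
7 | n-heptylmagnesium bromide | CCCCCCC[Mg]Br | starting material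
8 | (6S,7R)-6-chloro-1-(trimethylsilyl)tetradeca-1,3-diyn-7-ol | C[Si](C)(C)C#CC#CC[C@H](Cl)[C@H](O)CCCCCCC | intermediate
9 | (6S,7R)-6-chlorotetradeca-1,3-diyn-7-ol | C#CC#CC[C@H](Cl)[C@H](O)CCCCCCC | intermediate
10 | (2R,3R)-2-heptyl-3-(penta-2,4-diyn-1-yl)oxirane | C#CC#CC[C@H]1O[C@@H]1CCCCCCC | intermediate
11 | acrolein | C=CC=O | starting material
12 | methylzinc diynide of 10, methyl{5-[(2R,3R)-3-heptyloxiran-2-yl]penta-1,3-diyn-1-yl}zinc | C[Zn]C#CC#CC[C@H]1O[C@@H]1CCCCCCC | intermediate
13 | (3S)-8-[(2R,3R)-3-heptyloxiran-2-yl]oct-1-ene-4,6-diyn-3-ol | C=C[C@@H](C#CC#CC[C@H]1O[C@@H]1CCCCCCC)O | intermediate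
14 | linoleic acid, (9Z,12Z)-octadeca-9,12-dienoic acid | CCCCC/C=C\C/C=C\CCCCCCCC(=O)O | starting material
15 | (3S)-8-[(2R,3R)-3-heptyloxiran-2-yl]oct-1-ene-4,6-diyn-3-yl (9Z,12Z)-octadeca-9,12-dienoate | C=C[C@@H](C#CC#CC[C@H]1O[C@@H]1CCCCCCC)OC(=O)CCCCCCC/C=C\C/C=C\CCCCC | target

Total step count: 7. Longest linear sequence: 7 steps (1 → 15).

Steps most likely to fail

1. Step 4. The facial preference at the aldehyde may be too weak, or the Grignard reagent may act as a base, causing epimerisation at C9 or loss of HCl toward a conjugated enynal. Fallback: the oxirane is made by reagent-controlled epoxidation instead of by the chlorohydrin. It sets out from 1 (converted to 3 as in step 1) and commercial (E)-dec-2-en-1-ol F1. Sharpless asymmetric epoxidation (Ti(OiPr)4, D-(−)-diethyl tartrate, t-BuOOH, 4 Å molecular sieves, CH2Cl2, −20 °C) should give [(2R,3R)-3-heptyloxiran-2-yl]methanol F2. Triflation (Tf2O, 2,6-lutidine, CH2Cl2, −78 °C) gives [(2R,3R)-3-heptyloxiran-2-yl]methyl trifluoromethanesulfonate F3. Displacement at the primary carbon by 3 (THF/DMPU, −78 °C) gives trimethyl{5-[(2R,3R)-3-heptyloxiran-2-yl]penta-1,3-diyn-1-yl}silane F4. K2CO3 in MeOH removes silicon, and the route is rejoined at 10.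

2. Step 3. Catalyst control may be incomplete, the α-chloro aldehyde may racemise through its enol or enamine during isolation, or a second chlorination may occur; any minor enantiomer would become a diastereomeric impurity after step 6. Fallback: both oxirane centres are set on an alkene and no chloroaldehyde is made. It sets out from 3 (from 1) and (E)-1-bromodec-2-ene F5. Copper-catalysed SN2 coupling (CuI cat., THF/DMF, −20 °C → rt) should give (E)-trimethyl(tetradec-6-ene-1,3-diyn-1-yl)silane F6. Shi epoxidation (1,2:4,5-di-O-isopropylidene-β-D-erythro-2,3-hexodiulo-2,6-pyranose, KHSO5, K2CO3, MeCN/dimethoxymethane/H2O, 0 °C) is expected to give the (R,R)-oxirane, the silyl epoxide F4 described above. K2CO3 in MeOH then rejoins the route at 10.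

3. Step 6. Zincation of the sensitive terminal diyne may be slow so that it oligomerises, conversion may stall, or the facial selectivity may be low or of the wrong sense. Fallback: the C3 centre is obtained by resolution instead of asymmetric catalysis. It sets out from 10; deprotonation (n-BuLi, THF, −78 °C) and addition to acrolein 11 should give the C3-epimeric (3RS)-8-[(2R,3R)-3-heptyloxiran-2-yl]oct-1-ene-4,6-diyn-3-ol F7. Lipase-catalysed acylation (Candida antarctica lipase B, vinyl acetate, hexane, rt) is expected, from the usual size preference of lipases for secondary alcohols with the diynyl arm as the large group, to acetylate the 3R epimer to (3R)-8-[(2R,3R)-3-heptyloxiran-2-yl]oct-1-ene-4,6-diyn-3-yl acetate F8. The unreacted 3S alcohol is separated, and the route is rejoined at 13.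

Further compounds
F1 | step 4 | (E)-dec-2-en-1-ol | CCCCCCC/C=C/CO
F2 | step 4 | [(2R,3R)-3-heptyloxiran-2-yl]methanol | OC[C@H]1O[C@@H]1CCCCCCC
F3 | step 4 | [(2R,3R)-3-heptyloxiran-2-yl]methyl trifluoromethanesulfonate | O=S(=O)(OC[C@H]1O[C@@H]1CCCCCCC)C(F)(F)F
F4 | step 4 | trimethyl{5-[(2R,3R)-3-heptyloxiran-2-yl]penta-1,3-diyn-1-yl}silane | C[Si](C)(C)C#CC#CC[C@H]1O[C@@H]1CCCCCCC
F5 | step 3 | (E)-1-bromodec-2-ene | CCCCCCC/C=C/CBr
F6 | step 3 | (E)-trimethyl(tetradec-6-ene-1,3-diyn-1-yl)silane | C[Si](C)(C)C#CC#CC/C=C/CCCCCCC
F7 | step 6 | (3RS)-8-[(2R,3R)-3-heptyloxiran-2-yl]oct-1-ene-4,6-diyn-3-ol | C=CC(O)C#CC#CC[C@H]1O[C@@H]1CCCCCCC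
F8 | step 6 | (3R)-8-[(2R,3R)-3-heptyloxiran-2-yl]oct-1-ene-4,6-diyn-3-yl acetate | C=C[C@H](C#CC#CC[C@H]1O[C@@H]1CCCCCCC)OC(C)=O
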